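**Plan**

Ring letters: A is the benzo ring and C the pyranone ring of the chromanone, B is the aryl ring on C3, D is the dimethylpyran.
Retrosynthesis: the 7-OH/C4=O pair goes back to a 7-silyl ether and a C4 alcohol. Ring D is then cut at C5'–CH= and O–C(CH3)2 to a 4'-O-(1,1-dimethylpropargyl) ether, itself from a phenol and 3-chloro-3-methylbut-1-yne. Last, C3–C1' is cut to 7-hydroxychroman-4-one and 4-bromo-3-methoxyphenol.
Enabling feature: ring D is fused to ring B through the oxygen on C4' and the carbon C5'. In the open phenol C5' carries hydrogen, lies para to the 2'-methoxy group and is the unhindered ortho position, so a propargyl ether on O4' can deliver both ring D bonds.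
Forward: rings A and C are bought as one piece, ring B is joined at C3 by palladium-catalysed ketone arylation, ring D is closed by the thermal cascade, then C4 is oxidised and O7 unmasked.
Stereochemistry: C3 (S) comes from a ruthenium-catalysed transfer hydrogenation with dynamic kinetic resolution giving the cis-(3S,4S) chromanol. C3 stays at the non-enolisable alcohol level through the hot step, and the auxiliary C4 centre is erased by a late non-basic oxidation.

Key step: step 7

Assumption: RuCl(p-cymene)[(S,S)-TsDPEN] is taken to give the 4S carbinol, as it does with 1-tetralone and chroman-4-one; with the cis-selective resolution this fixes C3 as S.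

**Route**

Step 1
Reactants: 1 4-bromo-3-methoxyphenol
Product: 2 4-(benzyloxy)-1-bromo-2-methoxybenzene
Conditions: BnBr, K2CO3, DMF, rt
Reagents that add atoms: benzyl bromide, BrCc1ccccc1
Why: Williamson ether synthesis masks the future O4' with a group that tolerates palladium enolate chemistry and can be removed by hydrogenolysis while the molecule still has no alkene.

Step 2
Reactants: 3 7-hydroxychroman-4-one
Product: 4 7-(triisopropylsilyloxy)chroman-4-one
Conditions: TIPSCl, imidazole, DMF, rt
Reagents that add atoms: triisopropylsilyl chloride, CC(C)[Si](Cl)(C(C)C)C(C)C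
Why: Imidazole-promoted silylation of the phenol gives a bulky aryl silyl ether that should survive phosphate base, hydrogenolysis, formate reduction and heat, and that fluoride removes at the end without base.

Step 3
Reactants: 2 4-(benzyloxy)-1-bromo-2-methoxybenzene; 4 7-(triisopropylsilyloxy)chroman-4-one
Product: 5 racemic 3-[4-(benzyloxy)-2-methoxyphenyl]-7-(triisopropylsilyloxy)chroman-4-one
Conditions: Pd(OAc)2 (cat.), XPhos, K3PO4, toluene, 90 °C
Reagents that add atoms: none
Why: Palladium-catalysed α-arylation of the ketone enolate (Buchwald–Hartwig type) forms C3–C1', with the bulky biaryl phosphine handling the electron-rich ortho-methoxy bromide, the mild phosphate base limiting ring C opening and silyl loss, the ortho substituent discouraging a second arylation, and C3 arising racemic as the later resolution requires.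

Step 4
Reactants: 5 racemic 3-[4-(benzyloxy)-2-methoxyphenyl]-7-(triisopropylsilyloxy)chroman-4-one
Product: 6 racemic 3-(4-hydroxy-2-methoxyphenyl)-7-(triisopropylsilyloxy)chroman-4-one
Conditions: H2 (1 atm), Pd/C, EtOAc, rt
Reagents that add atoms: none
Why: Catalytic hydrogenolysis cleaves the aryl benzyl ether quickly, while the electron-rich aryl ketone and the silyl ether should be untouched in a non-protic solvent.

Step 5
Reactants: 6 racemic 3-(4-hydroxy-2-methoxyphenyl)-7-(triisopropylsilyloxy)chroman-4-one
Product: 7 (3S,4S)-3-(4-hydroxy-2-methoxyphenyl)-7-(triisopropylsilyloxy)chroman-4-ol (cis)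
Conditions: RuCl(p-cymene)[(S,S)-TsDPEN] (cat.), HCO2H/Et3N (5:2), EtOAc, 40 °C
Reagents that add atoms: none
Why: In this Noyori asymmetric transfer hydrogenation with dynamic kinetic resolution C3 racemises through the enol in the amine buffer while the catalyst reduces one ketone enantiomer from the face opposite the C3 aryl group, so the catalyst sets C4 (S) and the cis-selective resolution sets C3 (S).

Step 6
Reactants: 7 (3S,4S)-3-(4-hydroxy-2-methoxyphenyl)-7-(triisopropylsilyloxy)chroman-4-ol; 8 3-chloro-3-methylbut-1-yne
Product: 9 (3S,4S)-3-[2-methoxy-4-(2-methylbut-3-yn-2-yloxy)phenyl]-7-(triisopropylsilyloxy)chroman-4-ol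
Conditions: DBU, CuCl2·2H2O (cat.), MeCN, 0 °C to rt
Reagents that add atoms: none
Why: Copper-catalysed O-propargylation of a phenol with a tertiary propargylic chloride reacts only at the phenoxide formed by DBU, so the neutral C4 alcohol and the aryl silyl ether should be left alone.

Step 7
Reactants: 9 (3S,4S)-3-[2-methoxy-4-(2-methylbut-3-yn-2-yloxy)phenyl]-7-(triisopropylsilyloxy)chroman-4-ol
Product: 13 (3S,4S)-3-(7-methoxy-2,2-dimethyl-2H-chromen-6-yl)-7-(triisopropylsilyloxy)chroman-4-ol, via allenyl cyclohexadienone 10 (not isolated), via ortho-allenylphenol 11 (not isolated), via ortho-quinone methide 12 (not isolated)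
Conditions: N,N-diethylaniline, 180 °C, argon
Reagents that add atoms: none
Why: Heating triggers an aryl propargyl Claisen [3,3]-shift of the dimethylpropargyl group from O4' to the free ortho carbon C5' to give dienone 10, which enolises to phenol 11, and a 1,5-hydrogen shift from the phenol oxygen to the central allene carbon then gives the Z-configured ortho-quinone methide 12. Ring D closes by a thermally allowed disrotatory oxa-6π electrocyclisation of 12, which forms the O–C(CH3)2 bond of a six-membered 2H-pyran and restores the aromaticity of ring B. The closest known reaction type is the thermal conversion of aryl 1,1-dimethylpropargyl ethers into 2,2-dimethyl-2H-chromenes, which the geminal methyl groups accelerate. No lasting stereocentre is created (the sp3 C5' of 10 is erased on enolisation), and C3 and C4 are not enolisable at the alcohol level, so the cis-(3S,4S) array should pass through the heat unchanged. The step needs site selectivity between C5' and C3': C3' is wedged between the methoxy group and the ether oxygen, whereas C5' has only C6'–H as neighbour and lies para to the methoxy group, so the linear pyran should dominate, and the basic solvent scavenges traces of acid that could dehydrate C4.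

Step 8
Reactants: 13 (3S,4S)-3-(7-methoxy-2,2-dimethyl-2H-chromen-6-yl)-7-(triisopropylsilyloxy)chroman-4-ol
Product: 14 (3S)-3-(7-methoxy-2,2-dimethyl-2H-chromen-6-yl)-7-(triisopropylsilyloxy)chroman-4-one
Conditions: Dess–Martin periodinane, NaHCO3, CH2Cl2, 0 °C to rt
Reagents that add atoms: none
Why: Dess–Martin oxidation of the secondary benzylic alcohol under bicarbonate buffering is non-basic, so the now enolisable C3 centre, the chromene alkene and the aryl silyl ether should be preserved while the auxiliary C4 centre is removed.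

Step 9
Reactants: 14 (3S)-3-(7-methoxy-2,2-dimethyl-2H-chromen-6-yl)-7-(triisopropylsilyloxy)chroman-4-one
Product: 15 (3S)-7-hydroxy-3-(7-methoxy-2,2-dimethyl-2H-chromen-6-yl)chroman-4-one
Conditions: TBAF, AcOH (1:1), THF, 0 °C
Reagents that add atoms: none
Why: Fluoride-mediated desilylation of an aryl silyl ether activated by the para carbonyl should be fast at 0 °C, and the acetic acid buffer keeps free fluoride and phenoxide basicity down so that C3 does not epimerise.

**Compound list**

1 | 4-bromo-3-methoxyphenol | COc1cc(O)ccc1Br | starting material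
2 | 4-(benzyloxy)-1-bromo-2-methoxybenzene | COc1cc(OCc2ccccc2)ccc1Br | intermediate
3 | 7-hydroxychroman-4-one | O=C1CCOc2cc(O)ccc12 | starting material
4 | 7-(triisopropylsilyloxy)chroman-4-one | O=C1CCOc2cc(O[Si](C(C)C)(C(C)C)C(C)C)ccc12 | intermediate
5 | racemic 3-[4-(benzyloxy)-2-methoxyphenyl]-7-(triisopropylsilyloxy)chroman-4-one | COc1cc(OCc2ccccc2)ccc1C1COc2cc(O[Si](C(C)C)(C(C)C)C(C)C)ccc2C1=O | intermediate
6 | racemic 3-(4-hydroxy-2-methoxyphenyl)-7-(triisopropylsilyloxy)chroman-4-one | COc1cc(O)ccc1C1COc2cc(O[Si](C(C)C)(C(C)C)C(C)C)ccc2C1=O | intermediate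
7 | (3S,4S)-3-(4-hydroxy-2-methoxyphenyl)-7-(triisopropylsilyloxy)chroman-4-ol (cis) | O[C@@H]1c2ccc(O[Si](C(C)C)(C(C)C)C(C)C)cc2OC[C@@H]1c1ccc(O)cc1OC | intermediate
8 | 3-chloro-3-methylbut-1-yne | CC(C)(Cl)C#C | starting material
9 | (3S,4S)-3-[2-methoxy-4-(2-methylbut-3-yn-2-yloxy)phenyl]-7-(triisopropylsilyloxy)chroman-4-ol | O[C@@H]1c2ccc(O[Si](C(C)C)(C(C)C)C(C)C)cc2OC[C@@H]1c1ccc(OC(C)(C)C#C)cc1OC | intermediate
10 | 4-[(3S,4S)-4-hydroxy-7-(triisopropylsilyloxy)chroman-3-yl]-3-methoxy-6-(3-methylbuta-1,2-dien-1-yl)cyclohexa-2,4-dien-1-one (C6 of the dienone undefined) | O[C@@H]1c2ccc(O[Si](C(C)C)(C(C)C)C(C)C)cc2OC[C@@H]1C1=CC(C=C=C(C)C)C(=O)C=C1OC | intermediate (not isolated)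
11 | (3S,4S)-3-[4-hydroxy-2-methoxy-5-(3-methylbuta-1,2-dien-1-yl)phenyl]-7-(triisopropylsilyloxy)chroman-4-ol | O[C@@H]1c2ccc(O[Si](C(C)C)(C(C)C)C(C)C)cc2OC[C@@H]1c1cc(C=C=C(C)C)c(O)cc1OC | intermediate (not isolated)
12 | (6Z)-4-[(3S,4S)-4-hydroxy-7-(triisopropylsilyloxy)chroman-3-yl]-3-methoxy-6-(3-methylbut-2-en-1-ylidene)cyclohexa-2,4-dien-1-one | O[C@@H]1c2ccc(O[Si](C(C)C)(C(C)C)C(C)C)cc2OC[C@@H]1C1=C/C(=C/C=C(C)C)C(=O)C=C1OC | intermediate (not isolated)
13 | (3S,4S)-3-(7-methoxy-2,2-dimethyl-2H-chromen-6-yl)-7-(triisopropylsilyloxy)chroman-4-ol | O[C@@H]1c2ccc(O[Si](C(C)C)(C(C)C)C(C)C)cc2OC[C@@H]1c1cc2C=CC(C)(C)Oc2cc1OC | intermediate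
14 | (3S)-3-(7-methoxy-2,2-dimethyl-2H-chromen-6-yl)-7-(triisopropylsilyloxy)chroman-4-one | O=C1c2ccc(O[Si](C(C)C)(C(C)C)C(C)C)cc2OC[C@@H]1c1cc2C=CC(C)(C)Oc2cc1OC | intermediate
15 | (3S)-7-hydroxy-3-(7-methoxy-2,2-dimethyl-2H-chromen-6-yl)chroman-4-one | COc1cc2c(cc1[C@H]1COc3cc(O)ccc3C1=O)C=CC(C)(C)O2 | target

**Step count**

Total: 9 steps. Longest linear sequence: 8 steps (1 through steps 1 and 3–9, or equally 3 through steps 2 and 3–9).

**Steps most likely to fail**

Step 3 (α-arylation). Under base the chromanone enolate may open ring C by β-elimination of the ring A phenoxide, the product may be arylated a second time, or oxidative addition to the hindered electron-rich bromide may be too slow. The fallback sets out from 2 and comes back at 6; it makes the C3–C1' bond by Suzuki–Miyaura coupling on an isoflavone. Bromide 2 is lithiated (n-BuLi, THF, −78 °C) and quenched with B(OiPr)3 to give [4-(benzyloxy)-2-methoxyphenyl]boronic acid F1. Commercial 2',4'-dihydroxyacetophenone is silylated at the non-chelated 4'-OH (TIPSCl, imidazole) to 1-[2-hydroxy-4-(triisopropylsilyloxy)phenyl]ethan-1-one F2. This is condensed with DMF dimethyl acetal to (E)-3-(dimethylamino)-1-[2-hydroxy-4-(triisopropylsilyloxy)phenyl]prop-2-en-1-one F3, and iodine cyclises it to 3-iodo-7-(triisopropylsilyloxy)-4H-chromen-4-one F4. Coupling of F1 with F4 (PdCl2(dppf), K3PO4, dioxane, 80 °C) should give 3-[4-(benzyloxy)-2-methoxyphenyl]-7-(triisopropylsilyloxy)-4H-chromen-4-one F5. Hydrogenation over Pd/C in EtOAc should saturate C2–C3 and remove the benzyl group in one operation, giving 6.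

Step 7 (thermal cascade). The sigmatropic shift may go partly to C3' and give the angular pyran, or the hot medium may dehydrate the free C4 alcohol. The fallback sets out from 9 and comes back at 13; it replaces the pericyclic cascade by an electrophilic ring closure at room temperature. Ph3PAuNTf2 (cat.) in CH2Cl2 should activate the alkyne for a 6-endo-dig hydroarylation by C5', the position para to the methoxy group that is favoured both electronically and sterically. This path makes no new compound (F0).

Step 9 (final desilylation). Enolisation of the α-aryl ketone during fluoride treatment may erode the C3 configuration. The fallback sets out from 13 and comes back at 15; it reverses the order of the last two operations. TBAF in THF removes the silyl group from 13 while C3 is still non-enolisable, giving (3S,4S)-3-(7-methoxy-2,2-dimethyl-2H-chromen-6-yl)chroman-4,7-diol F6. Activated MnO2 in CH2Cl2 should then oxidise the benzylic C4 alcohol on a neutral surface in the presence of the free phenol to give 15.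

**Further compounds**

F1 | step 3 | [4-(benzyloxy)-2-methoxyphenyl]boronic acid | COc1cc(OCc2ccccc2)ccc1B(O)O
F2 | step 3 | 1-[2-hydroxy-4-(triisopropylsilyloxy)phenyl]ethan-1-one | CC(=O)c1ccc(O[Si](C(C)C)(C(C)C)C(C)C)cc1O
F3 | step 3 | (E)-3-(dimethylamino)-1-[2-hydroxy-4-(triisopropylsilyloxy)phenyl]prop-2-en-1-one | CN(C)/C=C/C(=O)c1ccc(O[Si](C(C)C)(C(C)C)C(C)C)cc1O
F4 | step 3 | 3-iodo-7-(triisopropylsilyloxy)-4H-chromen-4-one | O=c1c(I)coc2cc(O[Si](C(C)C)(C(C)C)C(C)C)ccc12
F5 | step 3 | 3-[4-(benzyloxy)-2-methoxyphenyl]-7-(triisopropylsilyloxy)-4H-chromen-4-one | COc1cc(OCc2ccccc2)ccc1-c1coc2cc(O[Si](C(C)C)(C(C)C)C(C)C)ccc2c1=O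
F0 | step 7 | none | none
F6 | step 9 | (3S,4S)-3-(7-methoxy-2,2-dimethyl-2H-chromen-6-yl)chroman-4,7-diol | O[C@@H]1c2ccc(O)cc2OC[C@@H]1c1cc2C=CC(C)(C)Oc2cc1OC
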